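The data stem from a simulated flask from invented constants.

The vessel changes how much substrate stands unopened at a given moment, so that is the quick number worth having before any yield.

| setting | Wednesday's | Sunday's | Tuesday's | autumn | dawn | midnight | noon |
|---|---|---|---|---|---|---|---|
| substrate | 0.050 M | 0.025 M | 0.038 M | 0.050 M (fed, over 24.0 min) | 0.050 M | 0.050 M | 0.050 M |
| reagent | 0.10 M | 0.10 M | 0.10 M | 0.100 M | 0.100 M | 0.100 M | 0.100 M (fed, over 24.0 min) |
| capture agent | 5 mM | 5 mM | 5 mM | 5.00 mM | 5.00 mM | 5.00 mM | 5.00 mM |
| remark | run made earlier | run made earlier | run made earlier | a stirred flask in which substrate is dosed at a steady rate over 24.0 min without added volume, worked up at 30 min | a closed flask charged with all of it at once and left for 30 min | a single well-mixed tank run continuously and read at steady state, 30 min in it on average | a stirred flask in which reagent is dosed at a steady rate over 24.0 min without added volume, worked up at 30 min |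
| time |  |  |  | 30 min | 30 min |  | 30 min |

| run | time / min | open intermediate / % | target / % |
|---|---|---|---|
| Wednesday's | 1.33 | 13.7 | 1.8 |
| Wednesday's | 3.00 | 22.8 | 3.1 |
| Wednesday's | 8.00 | 35.1 | 10.4 |
| Wednesday's | 20.0 | 36.9 | 20.2 |
| Sunday's | 2.50 | 21.1 | 3.0 |
| Sunday's | 6.00 | 35.4 | 6.7 |
| Sunday's | 12.0 | 41.1 | 16.3 |
| Sunday's | 20.0 | 38.5 | 19.9 |
| Tuesday's | 2.50 | 21.6 | 2.1 |
| Tuesday's | 6.00 | 32.6 | 8.6 |
| Tuesday's | 12.0 | 38.9 | 14.5 |
| Tuesday's | 20.0 | 36.2 | 20.5 |

(readings scatter by 1 percentage point)

- the set-up with the highest amount of open intermediate at the outlet or at the end, in percent of the substrate put in ("none" if the first two lie within 2 percentage points) (autumn / dawn / midnight / noon / none)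
- amount of open intermediate at the outlet or at the end, in percent of the substrate put in, autumn
- amount of open intermediate at the outlet or at the end, in percent of the substrate put in, dawn
- amount of open intermediate at the outlet or at the end, in percent of the substrate put in, midnight
- amount of open intermediate at the outlet or at the end, in percent of the substrate put in, noon

- the stated concentrations are those of everything mixed, before any reaction; amounts are the same in each set-up
- the feed brings no volume worth counting
- the earlier runs were made in a closed, stirred flask

At 2.50 min, open intermediate plus target reads 24.1% in Sunday's run from 0.025 M substrate. At 2.50 min, Tuesday's run from 0.038 M reads 23.7%, the same within scatter. Opening therefore reads as pseudo-first-order in substrate, and these two readings give a constant of 0.109 /min at 0.10 M reagent.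

Dividing that constant by the feed rate, one charge per 24.0 min, gives 2.62, a ratio free of time: the dosing number, opening speed over feeding speed. A feed balance with opening as the sole loss then puts 35.4% of the charge in the autumn flask at the end of the feed, and 18.4% at 30 min. The dawn flask, on the same constant, is reckoned to keep 3.77% at 30 min. So the reckoning has the autumn flask at 30 min still opening substrate at 4.88 times the dawn rate, while in Sunday's closed flask open intermediate reads 41.1% at 12.0 min and 38.5% at 20.0 min. This reckoning picks autumn over dawn but gives no yield figure.

The forecast, your hunch, has 37% for autumn, 33.5% for dawn, 31% for midnight and 34.5% for noon, holding that “Substrate dosing keeps material younger”.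

The flasks give 36.4% for autumn, 31.9% for dawn, 27.5% for midnight and 28.3% for noon, with autumn first.

    open intermediate + capture agent → trapped intermediate (k = 0.560 /M/min)
    substrate + reagent → open intermediate + by-product (k = 1.20 /M/min)
    open intermediate ⇌ isomer of the product (K = 200, k = 0.0290 /min)
    open intermediate ⇌ target (K = 0.560, k = 0.0810 /min)
    2 substrate → self-condensation product (k = 0.310 /M/min)

The autumn flask holds 36.3% substrate at 24.0 min against the reckoned 35.4%, and 21% at 30.0 min against 18.4%. Its neighbouring flask is charged with 0.17 M reagent instead of 0.100 M. Taking opening as first order in reagent, the dosing number there becomes 4.46, which reckons 7.29% substrate at 30 min. That neighbouring flask holds 8.9% substrate at 30.0 min, with 43.2% open intermediate.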